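## Retrosynthetic overview

1. Target 26 ⇐ site- and face-selective epoxidation of the 4,5-E alkene of trienolide 25; 25 ⇐ oxidative lactonisation (O6 onto C12) once the C8 and C9 esters are in place.
2. C8 methacrylate (SN2 on an α-bromo ketone) and C9 acetate (ketone reduction) ⇐ enolate of a ten-membered ketone.
3. Ten-membered ring ⇐ anionic oxy-Cope ring expansion (C4–C9 broken, C6–C7 formed) of a 5,6-dialkenylcyclohexenol; the ring-cis C1=C10 ester is inherited from the six-membered ring.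
4. Cyclohexadienone ⇐ catalytic asymmetric dearomative Claisen rearrangement of the allyl ether of methyl 3-methylsalicylate; this creates quaternary C4, the only stereocentre set by a reagent.
5. Ring order: benzene ring → cyclohexadienone → ten-membered carbocycle → γ-lactone → epoxide.

Locants C1–C15 in the explanations are the germacrane positions of the target (ring C1–C10, lactone carbons C11–C13, ester carbon C14, ring methyl C15). In the six-membered intermediates C4 is ring position 5 and C9 is ring position 6; the ten-membered intermediates are named with germacrane locants. TBS = tert-butyl(dimethyl)silyl.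

The enantiomer of the copper–bis(oxazoline) catalyst in step 2 is chosen so that (5R)-4 is formed.

## Route

Step 1
Reactants: 1 methyl 2-hydroxy-3-methylbenzoate (methyl 3-methylsalicylate); 2 allyl bromide
Product: 3 methyl 3-methyl-2-(prop-2-en-1-yloxy)benzoate
Conditions: K2CO3, acetone, reflux
Reagents that add atoms: none
Why: Williamson etherification (SN2) of the phenoxide on the allylic bromide in a polar solvent gives clean O-alkylation, and no stereocentre is formed.

Step 2
Reactants: 3 methyl 3-methyl-2-(prop-2-en-1-yloxy)benzoate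
Product: 4 methyl (5R)-5-methyl-6-oxo-5-(prop-2-en-1-yl)cyclohexa-1,3-diene-1-carboxylate
Conditions: [Cu(t-Bu-box)](SbF6)2 (10 mol %; ligand enantiomer chosen for (5R)-4), 4 Å MS, CH2Cl2, 0 → 20 °C
Reagents that add atoms: none
Why: Proposed new method: a cationic bis(oxazoline) complex of divalent copper, chelated by the ether oxygen and the ester carbonyl (the two-point binding of the Hiersemann catalytic asymmetric Claisen rearrangement of 2-alkoxycarbonyl allyl vinyl ethers, the closest known reaction type, together with dearomative Claisen rearrangements of naphthyl allyl ethers), polarises the O–allyl bond so that the concerted [3,3] shift runs at or below room temperature; the allyl terminus should bond to the electron-richer methyl-bearing ortho carbon C4 rather than the ester-bearing one, the chiral pocket selects the arene face to give (5R)-4, the blocked dienone cannot re-aromatise, and staying at or below 20 °C should hold back the onward Cope shift to the para position, which is a thermal process of about 80 °C.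

Step 3
Reactants: 4 methyl (5R)-5-methyl-6-oxo-5-(prop-2-en-1-yl)cyclohexa-1,3-diene-1-carboxylate
Product: 6 methyl (5R)-5-methyl-6-oxo-5-(2-oxoethyl)cyclohexa-1,3-diene-1-carboxylate, via vicinal diol 5 (not isolated)
Conditions: OsO4 (2 mol %), NaIO4 (3 equiv), 2,6-lutidine, dioxane/H2O 3:1, 20 °C
Reagents that add atoms: osmium tetroxide, O=[Os](=O)(=O)=O (catalytic, source of the new oxygen, regenerated by periodate); sodium periodate, [Na+].[O-]I(=O)(=O)=O
Why: Lemieux–Johnson oxidative cleavage, in which electrophilic OsO4 should dihydroxylate only the isolated terminal alkene (the ring alkenes are deactivated by ketone and ester) and NaIO4 cleaves the diol, removing one carbon as formaldehyde and leaving C4 untouched.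

Step 4
Reactants: 6 methyl (5R)-5-methyl-6-oxo-5-(2-oxoethyl)cyclohexa-1,3-diene-1-carboxylate
Product: 7 methyl (5S)-5-[(E)-2-(TBS-oxy)ethenyl]-5-methyl-6-oxocyclohexa-1,3-diene-1-carboxylate
Conditions: TBSOTf (1.2 equiv), Et3N (2 equiv), CH2Cl2, −78 → 0 °C
Reagents that add atoms: tert-butyldimethylsilyl trifluoromethanesulfonate (TBSOTf), CC(C)(C)[Si](C)(C)OS(=O)(=O)C(F)(F)F
Why: Soft enolisation (silyl triflate and amine) can only touch the CH2CHO unit because the dienone has no enolisable hydrogen, and the E enol ether is expected because the trans arrangement avoids the clash between the quaternary carbon and the silyloxy group (any Z isomer is removed by chromatography; the descriptor changes from R to S only through the priority rules).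

Step 5
Reactants: 7 methyl (5S)-5-[(E)-2-(TBS-oxy)ethenyl]-5-methyl-6-oxocyclohexa-1,3-diene-1-carboxylate
Product: 8 methyl (5S)-5-[(E)-2-(TBS-oxy)ethenyl]-5-methyl-6-oxocyclohex-1-ene-1-carboxylate
Conditions: H2 (1 atm), RhCl(PPh3)3 (5 mol %), toluene, 20 °C; filtered through Celite and used crude at once
Reagents that add atoms: none
Why: Homogeneous hydrogenation with Wilkinson's catalyst should saturate the cis-disubstituted γ,δ-alkene C2=C3 of the dienone and leave the trisubstituted ester-bearing C1=C10 bond and the hindered trans silyl enol ether, and the neutral conditions avoid acid- or base-catalysed tautomerisation of the 2-acyl acrylate to its dienol, which is why 8 is not chromatographed.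

Step 6
Reactants: 9 2-bromoprop-2-en-1-ol
Product: 10 [(2-bromoprop-2-en-1-yl)oxy](tert-butyl)dimethylsilane
Conditions: TBSCl, imidazole, DMF, 20 °C
Reagents that add atoms: tert-butyldimethylsilyl chloride (TBSCl), CC(C)(C)[Si](C)(C)Cl
Why: Standard silylation of a primary alcohol by nucleophilic substitution at silicon; no stereocentre is involved.

Step 7
Reactants: 10 [(2-bromoprop-2-en-1-yl)oxy](tert-butyl)dimethylsilane; 11 (E)-1,2-bis(tributylstannyl)ethene
Product: 12 tributyl[(1E)-3-(TBS-oxymethyl)buta-1,3-dien-1-yl]stannane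
Conditions: 11 (2 equiv), Pd(PPh3)4 (5 mol %), toluene, 90 °C
Reagents that add atoms: none
Why: Stille cross-coupling of the vinyl bromide with one tin terminus of the excess distannane proceeds with retention, so the E geometry of the stannyl alkene is carried into the dienylstannane.

Step 8
Reactants: 8 methyl (5S)-5-[(E)-2-(TBS-oxy)ethenyl]-5-methyl-6-oxocyclohex-1-ene-1-carboxylate; 12 tributyl[(1E)-3-(TBS-oxymethyl)buta-1,3-dien-1-yl]stannane
Product: 15 methyl (5S,6R)-5-[(E)-2-(TBS-oxy)ethenyl]-6-[(1E)-3-(TBS-oxymethyl)buta-1,3-dien-1-yl]-6-hydroxy-5-methylcyclohex-1-ene-1-carboxylate, via dienyllithium 13 (not isolated), via dienylcerium dichloride 14 (not isolated)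
Conditions: 12 (1.5 equiv), MeLi (1.45 equiv), THF, −78 °C; CeCl3 (1.6 equiv), −78 °C; then 8, −78 °C; H2O
Reagents that add atoms: none
Why: Tin–lithium exchange and transmetalation give a weakly basic, oxophilic alkenylcerium reagent that is expected to add 1,2 to the hindered, enolisable, doubly activated ketone rather than attack C1 or deprotonate C2, and approach anti to the bulkier silyloxyvinyl group on C4 gives the (6R) carbinol with the two alkenyl groups trans (the C9 epimer would pass through the same chair in step 9).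

Step 9
Reactants: 15 methyl (5S,6R)-5-[(E)-2-(TBS-oxy)ethenyl]-6-[(1E)-3-(TBS-oxymethyl)buta-1,3-dien-1-yl]-6-hydroxy-5-methylcyclohex-1-ene-1-carboxylate
Product: 18 methyl (1(10)E,4E,6R,7S,8R)-8-bromo-4-methyl-9-oxo-6-(TBS-oxy)-7-[3-(TBS-oxy)prop-1-en-2-yl]cyclodeca-1(10),4-diene-10-carboxylate, via potassium alkoxide 16 (not isolated), via ring-expanded potassium enolate 17 (not isolated)
Conditions: KH (1.3 equiv), 18-crown-6 (1.3 equiv), THF, 0 → 20 °C; then −78 °C, NBS (1.3 equiv); H2O work-up, used promptly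
Reagents that add atoms: N-bromosuccinimide, O=C1CCC(=O)N1Br
Why: Anionic oxy-Cope rearrangement through the chair with ring carbon C3 and both terminal substituents equatorial breaks C4–C9 and forms C6–C7, transferring the C4 configuration into (6R,7S), giving the 4E alkene and keeping the ring-cis C1=C10 bond of the arene-derived ring (that ring alkene could only take part through a strained bicyclo[2.2.2] boat), and the ring-trans enolate is then brominated by NBS on its outer face, anti to the transannular C4=C5 bond, to give the (8R) bromide.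

Step 10
Reactants: 18 methyl (1(10)E,4E,6R,7S,8R)-8-bromo-4-methyl-9-oxo-6-(TBS-oxy)-7-[3-(TBS-oxy)prop-1-en-2-yl]cyclodeca-1(10),4-diene-10-carboxylate
Product: 19 methyl (1(10)E,4E,6R,7R,8S)-4-methyl-8-[(2-methylprop-2-enoyl)oxy]-9-oxo-6-(TBS-oxy)-7-[3-(TBS-oxy)prop-1-en-2-yl]cyclodeca-1(10),4-diene-10-carboxylate
Conditions: sodium methacrylate (2 equiv), methacrylic acid (2 equiv), DMF, 0 → 20 °C
Reagents that add atoms: sodium methacrylate, C=C(C)C(=O)[O-].[Na+]
Why: SN2 displacement of the carbonyl-activated α-bromide by carboxylate with inversion places the methacrylate (8S) cis to the C7 side chain, and the acid/carboxylate buffer is too weakly basic to deprotonate C2 or cause elimination.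

Step 11
Reactants: 19 methyl (1(10)E,4E,6R,7R,8S)-4-methyl-8-[(2-methylprop-2-enoyl)oxy]-9-oxo-6-(TBS-oxy)-7-[3-(TBS-oxy)prop-1-en-2-yl]cyclodeca-1(10),4-diene-10-carboxylate
Product: 20 methyl (1(10)E,4E,6R,7R,8S,9S)-9-hydroxy-4-methyl-8-[(2-methylprop-2-enoyl)oxy]-6-(TBS-oxy)-7-[3-(TBS-oxy)prop-1-en-2-yl]cyclodeca-1(10),4-diene-10-carboxylate
Conditions: NaBH4, CeCl3·7H2O, MeOH, −78 °C
Reagents that add atoms: none
Why: Luche reduction gives only 1,2-reduction of the acyl acrylate ketone, and hydride delivery to the outer face of C9 in the Felkin–Anh sense (anti to the C8 acyloxy group) gives the (9S) alcohol trans to the C8 ester.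

Step 12
Reactants: 20 methyl (1(10)E,4E,6R,7R,8S,9S)-9-hydroxy-4-methyl-8-[(2-methylprop-2-enoyl)oxy]-6-(TBS-oxy)-7-[3-(TBS-oxy)prop-1-en-2-yl]cyclodeca-1(10),4-diene-10-carboxylate
Product: 21 methyl (1(10)E,4E,6R,7R,8S,9S)-9-(acetyloxy)-4-methyl-8-[(2-methylprop-2-enoyl)oxy]-6-(TBS-oxy)-7-[3-(TBS-oxy)prop-1-en-2-yl]cyclodeca-1(10),4-diene-10-carboxylate
Conditions: Ac2O, pyridine, DMAP (cat.), CH2Cl2, 0 °C
Reagents that add atoms: acetic anhydride, CC(=O)OC(C)=O
Why: DMAP-catalysed acetylation of the secondary allylic alcohol, run immediately to forestall 1,2-acyl migration from O8; no stereocentre is touched.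

Step 13
Reactants: 21 methyl (1(10)E,4E,6R,7R,8S,9S)-9-(acetyloxy)-4-methyl-8-[(2-methylprop-2-enoyl)oxy]-6-(TBS-oxy)-7-[3-(TBS-oxy)prop-1-en-2-yl]cyclodeca-1(10),4-diene-10-carboxylate
Product: 22 methyl (1(10)E,4E,6R,7S,8S,9S)-9-(acetyloxy)-6-hydroxy-7-(3-hydroxyprop-1-en-2-yl)-4-methyl-8-[(2-methylprop-2-enoyl)oxy]cyclodeca-1(10),4-diene-10-carboxylate
Conditions: HF·pyridine, pyridine/THF, 0 → 20 °C
Reagents that add atoms: none
Why: Fluoride-mediated desilylation under mildly acidic conditions removes both silyl ethers and leaves the three esters and the allylic positions intact (the C7 descriptor changes only through the priority rules).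

Step 14
Reactants: 22 methyl (1(10)E,4E,6R,7S,8S,9S)-9-(acetyloxy)-6-hydroxy-7-(3-hydroxyprop-1-en-2-yl)-4-methyl-8-[(2-methylprop-2-enoyl)oxy]cyclodeca-1(10),4-diene-10-carboxylate
Product: 25 methyl (1(10)E,4E,6R,7S,8S,9S)-9-acetoxy-8-(methacryloyloxy)germacra-1(10),4,11(13)-trien-12,6-olid-14-oate, via hydroxy enal 23 (not isolated), via lactol 24 (not isolated)
Conditions: TEMPO (20 mol %), PhI(OAc)2 (2.5 equiv), CH2Cl2, 20 °C
Reagents that add atoms: none
Why: Oxidative lactonisation in which the oxoammonium oxidant takes only the primary allylic alcohol to the enal, the C6 hydroxyl closes the five-membered lactol and a second oxidation gives the α-methylene γ-lactone, its trans ring fusion following from the C6/C7 configuration set in step 9.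

Step 15
Reactants: 25 methyl (1(10)E,4E,6R,7S,8S,9S)-9-acetoxy-8-(methacryloyloxy)germacra-1(10),4,11(13)-trien-12,6-olid-14-oate
Product: 26 methyl (1(10)E,4R,5R,6S,7R,8S,9S)-9-acetoxy-4,5-epoxy-8-(methacryloyloxy)germacra-1(10),11(13)-dien-12,6-olid-14-oate (CNP0153978.3)
Conditions: mCPBA (1.1 equiv), NaHCO3, CH2Cl2, 0 °C
Reagents that add atoms: 3-chloroperoxybenzoic acid (mCPBA), O=C(OO)c1cccc(Cl)c1
Why: Prilezhaev epoxidation in which the 4,5-alkene is the only electron-rich double bond (the other three are conjugated to carbonyls) and, as in other 6,12-trans-lactonised germacranolides, is attacked on its exposed outer face (anti to the transannular C1=C10 unit, syn to H6) to give the (4R,5R) trans epoxide.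

## Compound list

1 | methyl 2-hydroxy-3-methylbenzoate | COC(=O)c1cccc(C)c1O | starting material
2 | allyl bromide | C=CCBr | starting material
3 | methyl 3-methyl-2-(prop-2-en-1-yloxy)benzoate | COC(=O)c1cccc(C)c1OCC=C | intermediate
4 | methyl (5R)-5-methyl-6-oxo-5-(prop-2-en-1-yl)cyclohexa-1,3-diene-1-carboxylate | COC(=O)C1=CC=C[C@@](C)(CC=C)C1=O | intermediate
5 | methyl (5R)-5-(2,3-dihydroxypropyl)-5-methyl-6-oxocyclohexa-1,3-diene-1-carboxylate (both carbinol epimers) | COC(=O)C1=CC=C[C@@](C)(CC(O)CO)C1=O | intermediate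
6 | methyl (5R)-5-methyl-6-oxo-5-(2-oxoethyl)cyclohexa-1,3-diene-1-carboxylate | COC(=O)C1=CC=C[C@@](C)(CC=O)C1=O | intermediate
7 | methyl (5S)-5-[(E)-2-(TBS-oxy)ethenyl]-5-methyl-6-oxocyclohexa-1,3-diene-1-carboxylate | COC(=O)C1=CC=C[C@@](C)(/C=C/O[Si](C)(C)C(C)(C)C)C1=O | intermediate
8 | methyl (5S)-5-[(E)-2-(TBS-oxy)ethenyl]-5-methyl-6-oxocyclohex-1-ene-1-carboxylate | COC(=O)C1=CCC[C@@](C)(/C=C/O[Si](C)(C)C(C)(C)C)C1=O | intermediate
9 | 2-bromoprop-2-en-1-ol | C=C(Br)CO | starting material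
10 | [(2-bromoprop-2-en-1-yl)oxy](tert-butyl)dimethylsilane | C=C(Br)CO[Si](C)(C)C(C)(C)C | intermediate
11 | (E)-1,2-bis(tributylstannyl)ethene | CCCC[Sn](CCCC)(CCCC)/C=C/[Sn](CCCC)(CCCC)CCCC | starting material
12 | tributyl[(1E)-3-(TBS-oxymethyl)buta-1,3-dien-1-yl]stannane | CCCC[Sn](CCCC)(CCCC)/C=C/C(=C)CO[Si](C)(C)C(C)(C)C | intermediate
13 | [(1E)-3-(TBS-oxymethyl)buta-1,3-dien-1-yl]lithium | [Li]/C=C/C(=C)CO[Si](C)(C)C(C)(C)C | intermediate
14 | dichloro[(1E)-3-(TBS-oxymethyl)buta-1,3-dien-1-yl]cerium | Cl[Ce](Cl)/C=C/C(=C)CO[Si](C)(C)C(C)(C)C | intermediate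
15 | methyl (5S,6R)-5-[(E)-2-(TBS-oxy)ethenyl]-6-[(1E)-3-(TBS-oxymethyl)buta-1,3-dien-1-yl]-6-hydroxy-5-methylcyclohex-1-ene-1-carboxylate | COC(=O)C1=CCC[C@@](C)(/C=C/O[Si](C)(C)C(C)(C)C)[C@]1(O)/C=C/C(=C)CO[Si](C)(C)C(C)(C)C | intermediate
16 | potassium alkoxide of 15 | COC(=O)C1=CCC[C@@](C)(/C=C/O[Si](C)(C)C(C)(C)C)[C@]1([O-])/C=C/C(=C)CO[Si](C)(C)C(C)(C)C.[K+] | intermediate
17 | potassium (1(10)E,4E,6R,7S,8Z)-enolate of methyl 4-methyl-9-oxo-6-(TBS-oxy)-7-[3-(TBS-oxy)prop-1-en-2-yl]cyclodeca-1(10),4-diene-10-carboxylate | [K+].[O-]/C1=C\[C@@H](C(=C)CO[Si](C)(C)C(C)(C)C)[C@H](O[Si](C)(C)C(C)(C)C)/C=C(\C)CC/C=C1/C(=O)OC | intermediate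
18 | methyl (1(10)E,4E,6R,7S,8R)-8-bromo-4-methyl-9-oxo-6-(TBS-oxy)-7-[3-(TBS-oxy)prop-1-en-2-yl]cyclodeca-1(10),4-diene-10-carboxylate | Br[C@@H]1[C@@H](C(=C)CO[Si](C)(C)C(C)(C)C)[C@H](O[Si](C)(C)C(C)(C)C)/C=C(\C)CC/C=C(/C(=O)OC)C1=O | intermediate
19 | methyl (1(10)E,4E,6R,7R,8S)-4-methyl-8-[(2-methylprop-2-enoyl)oxy]-9-oxo-6-(TBS-oxy)-7-[3-(TBS-oxy)prop-1-en-2-yl]cyclodeca-1(10),4-diene-10-carboxylate | C=C(C)C(=O)O[C@H]1[C@@H](C(=C)CO[Si](C)(C)C(C)(C)C)[C@H](O[Si](C)(C)C(C)(C)C)/C=C(\C)CC/C=C(/C(=O)OC)C1=O | intermediate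
20 | methyl (1(10)E,4E,6R,7R,8S,9S)-9-hydroxy-4-methyl-8-[(2-methylprop-2-enoyl)oxy]-6-(TBS-oxy)-7-[3-(TBS-oxy)prop-1-en-2-yl]cyclodeca-1(10),4-diene-10-carboxylate | C=C(C)C(=O)O[C@H]1[C@@H](C(=C)CO[Si](C)(C)C(C)(C)C)[C@H](O[Si](C)(C)C(C)(C)C)/C=C(\C)CC/C=C(/C(=O)OC)[C@@H]1O | intermediate
21 | methyl (1(10)E,4E,6R,7R,8S,9S)-9-(acetyloxy)-4-methyl-8-[(2-methylprop-2-enoyl)oxy]-6-(TBS-oxy)-7-[3-(TBS-oxy)prop-1-en-2-yl]cyclodeca-1(10),4-diene-10-carboxylate | C=C(C)C(=O)O[C@H]1[C@@H](C(=C)CO[Si](C)(C)C(C)(C)C)[C@H](O[Si](C)(C)C(C)(C)C)/C=C(\C)CC/C=C(/C(=O)OC)[C@@H]1OC(C)=O | intermediate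
22 | methyl (1(10)E,4E,6R,7S,8S,9S)-9-(acetyloxy)-6-hydroxy-7-(3-hydroxyprop-1-en-2-yl)-4-methyl-8-[(2-methylprop-2-enoyl)oxy]cyclodeca-1(10),4-diene-10-carboxylate | C=C(C)C(=O)O[C@H]1[C@@H](C(=C)CO)[C@H](O)/C=C(\C)CC/C=C(/C(=O)OC)[C@@H]1OC(C)=O | intermediate
23 | methyl (1(10)E,4E,6R,7S,8S,9S)-9-(acetyloxy)-6-hydroxy-4-methyl-8-[(2-methylprop-2-enoyl)oxy]-7-(3-oxoprop-1-en-2-yl)cyclodeca-1(10),4-diene-10-carboxylate | C=C(C)C(=O)O[C@H]1[C@@H](C(=C)C=O)[C@H](O)/C=C(\C)CC/C=C(/C(=O)OC)[C@@H]1OC(C)=O | intermediate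
24 | 12-hydroxy lactol of 25 (both C12 epimers; 6R,7S,8S,9S) | C=C(C)C(=O)O[C@H]1[C@H]2C(=C)C(O)O[C@@H]2/C=C(\C)CC/C=C(/C(=O)OC)[C@@H]1OC(C)=O | intermediate
25 | methyl (1(10)E,4E,6R,7S,8S,9S)-9-acetoxy-8-(methacryloyloxy)germacra-1(10),4,11(13)-trien-12,6-olid-14-oate | C=C(C)C(=O)O[C@H]1[C@H]2C(=C)C(=O)O[C@@H]2/C=C(\C)CC/C=C(/C(=O)OC)[C@@H]1OC(C)=O | intermediate
26 | methyl (1(10)E,4R,5R,6S,7R,8S,9S)-9-acetoxy-4,5-epoxy-8-(methacryloyloxy)germacra-1(10),11(13)-dien-12,6-olid-14-oate (CNP0153978.3) | C=C(C)C(=O)O[C@H]1[C@H]2C(=C)C(=O)O[C@@H]2[C@H]2O[C@]2(C)CC/C=C(/C(=O)OC)[C@@H]1OC(C)=O | target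

## Step count and risks

Total steps: 15. Longest linear sequence: 13 (steps 1–5 and 8–15; steps 6 and 7 make the side-chain stannane).

The three steps most likely to fail:

Step 2. The dearomative Claisen rearrangement is unprecedented on a benzene ring with a free para position; the risks are attack at the ester-bearing ortho carbon, onward Cope shift to the para position, and an unproven level of enantioselectivity. Fallback, substrate control by chirality transfer instead of catalyst control: setting out from 1, Mitsunobu etherification with (R)-but-3-en-2-ol (PPh3, DIAD, inversion) gives the aryl ether methyl 2-{[(2S)-but-3-en-2-yl]oxy}-3-methylbenzoate F1. Its Claisen rearrangement under achiral Lewis acid promotion (Eu(fod)3 or Cu(OTf)2/2,2'-bipyridine, at most 40 °C) through the chair with the methyl group equatorial relays the ether stereocentre to C4 and gives the crotyl dienone methyl (5R)-5-[(2E)-but-2-en-1-yl]-5-methyl-6-oxocyclohexa-1,3-diene-1-carboxylate F2. The same OsO4/NaIO4 cleavage then removes two carbons and returns to the route at aldehyde 6.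

Step 8. Ketone 8 is hindered, a doubly activated Michael acceptor at C1 and acidic at C2, so 1,4-addition or enolisation may win over 1,2-addition. Fallback, bring the C7–C8 unit in as an acetylide, which adds only 1,2: setting out from bromide 10, Sonogashira coupling with ethynyltrimethylsilane (PdCl2(PPh3)2, CuI, Et3N) gives the silyl enyne tert-butyl(dimethyl){[2-methylidene-4-(trimethylsilyl)but-3-yn-1-yl]oxy}silane F3, and K2CO3/MeOH gives the terminal enyne tert-butyl(dimethyl)[(2-methylidenebut-3-yn-1-yl)oxy]silane F4. Deprotonation with n-BuLi gives the lithium acetylide [3-(TBS-oxymethyl)but-3-en-1-yn-1-yl]lithium F5, and CeCl3 converts it into the cerium acetylide dichloro[3-(TBS-oxymethyl)but-3-en-1-yn-1-yl]cerium F6. Addition to ketone 8 at −78 °C gives the propargylic carbinol methyl (5S,6S)-5-[(E)-2-(TBS-oxy)ethenyl]-6-hydroxy-5-methyl-6-[3-(TBS-oxymethyl)but-3-en-1-yn-1-yl]cyclohex-1-ene-1-carboxylate F7. Ruthenium-catalysed trans-hydrosilylation ([Cp*Ru(MeCN)3]PF6, (EtO)3SiH) gives the vinylsilane methyl (5S,6R)-5-[(E)-2-(TBS-oxy)ethenyl]-6-hydroxy-5-methyl-6-[(1Z)-3-(TBS-oxymethyl)-2-(triethoxysilyl)buta-1,3-dien-1-yl]cyclohex-1-ene-1-carboxylate F8, and protodesilylation with AgF in wet THF/MeOH returns to the route at carbinol 15.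

Step 9. The desired chair rearrangement competes with a boat pathway through the ring alkene, the enolate may relax before it is trapped so that the face of bromination is not secure, and bromo ketone 18 may eliminate or epimerise. Fallback, an oxygen electrophile followed by Mitsunobu inversion: setting out from 15, the same KH/18-crown-6 rearrangement to enolate 17 is quenched at −78 °C with the Davis oxaziridine (2-(benzenesulfonyl)-3-phenyloxaziridine), which puts oxygen on the same outer face and gives the hydroxy ketone methyl (1(10)E,4E,6R,7R,8R)-8-hydroxy-4-methyl-9-oxo-6-(TBS-oxy)-7-[3-(TBS-oxy)prop-1-en-2-yl]cyclodeca-1(10),4-diene-10-carboxylate F9. Mitsunobu esterification with methacrylic acid (PPh3, DIAD) inverts C8 and returns to the route at 19, bypassing 18.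

## Further compounds

F1 | step 2 | methyl 2-{[(2S)-but-3-en-2-yl]oxy}-3-methylbenzoate | COC(=O)c1cccc(C)c1O[C@@H](C)C=C
F2 | step 2 | methyl (5R)-5-[(2E)-but-2-en-1-yl]-5-methyl-6-oxocyclohexa-1,3-diene-1-carboxylate | COC(=O)C1=CC=C[C@@](C)(C/C=C/C)C1=O
F3 | step 8 | tert-butyl(dimethyl){[2-methylidene-4-(trimethylsilyl)but-3-yn-1-yl]oxy}silane | C=C(CO[Si](C)(C)C(C)(C)C)C#C[Si](C)(C)C
F4 | step 8 | tert-butyl(dimethyl)[(2-methylidenebut-3-yn-1-yl)oxy]silane | C=C(CO[Si](C)(C)C(C)(C)C)C#C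
F5 | step 8 | [3-(TBS-oxymethyl)but-3-en-1-yn-1-yl]lithium | [Li]C#CC(=C)CO[Si](C)(C)C(C)(C)C
F6 | step 8 | dichloro[3-(TBS-oxymethyl)but-3-en-1-yn-1-yl]cerium | Cl[Ce](Cl)C#CC(=C)CO[Si](C)(C)C(C)(C)C
F7 | step 8 | methyl (5S,6S)-5-[(E)-2-(TBS-oxy)ethenyl]-6-hydroxy-5-methyl-6-[3-(TBS-oxymethyl)but-3-en-1-yn-1-yl]cyclohex-1-ene-1-carboxylate | COC(=O)C1=CCC[C@@](C)(/C=C/O[Si](C)(C)C(C)(C)C)[C@]1(O)C#CC(=C)CO[Si](C)(C)C(C)(C)C
F8 | step 8 | methyl (5S,6R)-5-[(E)-2-(TBS-oxy)ethenyl]-6-hydroxy-5-methyl-6-[(1Z)-3-(TBS-oxymethyl)-2-(triethoxysilyl)buta-1,3-dien-1-yl]cyclohex-1-ene-1-carboxylate | COC(=O)C1=CCC[C@@](C)(/C=C/O[Si](C)(C)C(C)(C)C)[C@]1(O)/C=C(\[Si](OCC)(OCC)OCC)C(=C)CO[Si](C)(C)C(C)(C)C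
F9 | step 9 | methyl (1(10)E,4E,6R,7R,8R)-8-hydroxy-4-methyl-9-oxo-6-(TBS-oxy)-7-[3-(TBS-oxy)prop-1-en-2-yl]cyclodeca-1(10),4-diene-10-carboxylate | O[C@@H]1[C@@H](C(=C)CO[Si](C)(C)C(C)(C)C)[C@H](O[Si](C)(C)C(C)(C)C)/C=C(\C)CC/C=C(/C(=O)OC)C1=O
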